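A small charge of coupling partner buys a small conversion: the blue run at 0.54 M holds its substrate near 75.8% from the first reading on, the violet run at 1.2 M near 51.8%, and the ochre run near 58.8%.

| flask | substrate | coupling partner | remark | time |
|---|---|---|---|---|
| blue | 0.80 M | 0.54 M | run made earlier |  |
| violet | 0.80 M | 1.2 M | run made earlier |  |
| ochre | 0.40 M | 0.80 M | run made earlier |  |
| flask | 0.80 M | 0.800 M |  | 40 min |

| run | time / min | substrate / % | single product / % |
|---|---|---|---|
| blue | 5.00 | 75 | 12 |
| blue | 15.0 | 77 | 10 |
| blue | 25.0 | 74 | 15 |
| blue | 40.0 | 77 | 9 |
| violet | 5.00 | 53 | 21 |
| violet | 15.0 | 50 | 22 |
| violet | 25.0 | 49 | 25 |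
| violet | 40.0 | 55 | 20 |
| ochre | 10.0 | 57 | 20 |
| ochre | 20.0 | 59 | 18 |
| ochre | 30.0 | 58 | 20 |
| ochre | 40.0 | 61 | 18 |

(each reading ± 2 percentage points)

- amount of substrate at 40 min, in percent of the substrate charged
- amount of single product at 40 min, in percent of the substrate charged
- amount of double product at 40 min, in percent of the substrate charged
- amount of triple product at 40 min, in percent of the substrate charged

- the numbers in the tables scatter by 2 percentage points (one standard deviation)
- a reading or a percentage of single product counts all its forms, free or not

You wanted a quick number, so here is mine. I assume each portion of partner either couples with substrate or decays by itself at first order, so the coupling share is substrate / (substrate + a constant). I replace the falling substrate by its mean, halfway between start and end. The runs then give 1.25 M, 1.28 M and 1.22 M. Their mean, 1.25 M, I call the capture concentration, the substrate level at which coupling and loss take equal shares of the partner.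

For this flask it gives a substrate drop of 0.277 M, leaving 65.4%. The error of the mean is small: the logarithmic mean is 0.652 M against 0.662 M. Single product reads about 46.4% of the substrate consumed, so I expect 16.1%.

Your forecast says substrate 66%, single product 16%, double product 15% and triple product 3%, on the ground that “The tables are flat from the first reading, so each run has already reached equilibrium”. We part on the remaining 18.5%: I expect little of it to be double product or triple product.

The flask gives substrate 64.5%, single product 15.7%, double product 0.308% and triple product 0.162%.

    substrate + coupling partner → single product (k = 0.0271 /M/s)
    coupling partner + single product → double product (k = 0.00176 /M/s)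
    coupling partner + double product → triple product (k = 0.0783 /M/s)
    coupling partner → decomposed reagent (k = 0.0315 /s)
    crystals ⇌ single product, rate k5*(cs5 - [single product]) while solid is left; crystals form when [single product] > cs5 (solubility = 0.380 M, k = 6.11 /s)
    single product ⇌ isomer of the product (K = 1.23, k = 0.00777 /s)

By 4.00 min the flask holds 0% of its coupling partner, the limiting reagent, with >99.9% of the coupling and >99.9% of the decay behind it. Single product passes into the isomer of the product, that step 99.8% done by 8.00 min, and the isomer stands at 19.3% at 40.0 min. Of the partner charged, substrate consumed equals 35.5%, and the capture concentration at the flask's mean substrate gives 34.4%. For the flask charged with 2.0 M of partner it gives 27.6% substrate, and that flask holds 29.9%.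

Readings and results were computed with made-up constants, and the scatter is random.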